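All runs were computed for an exercise; noise was put on by code.

Count amounts in percent of the starting material charged; the split below is a different fraction, isomer's share of isomer plus target.

| setting | Sunday's | Saturday's | flask |
|---|---|---|---|
| starting material | 0.050 M | 0.034 M | 0.050 M |
| solid reagent | 0.035 M | 0.035 M | 0.0350 M |
| remark | the very flask that is asked about, followed so far | run made earlier |  |
| time |  |  | 15 d |

Sunday's run (percent of the starting material charged)

| time / h | isomer of the product / % | target / % | starting material / % |
|---|---|---|---|
| 2.50 | 0 | 0 | 98 |
| 5.00 | 2 | 0 | 97 |
| 12.0 | 2 | 1 | 100 |
| 30.0 | 5 | 7 | 92 |

Saturday's run (percent of the starting material charged)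

| time / d | isomer of the product / % | target / % | starting material / % |
|---|---|---|---|
| 1.25 | 4 | 6 | 89 |
| 3.00 | 10 | 22 | 71 |
| 6.00 | 19 | 45 | 38 |
| 15.0 | 25 | 63 | 13 |

(each reading ± 1.5 percentage points)

- the analysis behind the earlier runs scatters by 1.5 percentage points, standard deviation
- at the start none of the solid reagent is in solution
- a reading or a percentage of target counts all its forms, free or not

- share of isomer of the product in isomer of the product plus target at 15 h
- share of isomer of the product in isomer of the product plus target at 2.5 d
- share of isomer of the product in isomer of the product plus target at 15 d
- which of isomer of the product and target there is more of at 15 d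

Picture a tank with two outlets, one into isomer of the product and one into target. Each outlet has its own time constant, but the answers ask for their ratio. Read it where the amounts are large. Saturday's last reading holds 25% isomer and 63% target, so you get 28.4% for the split, the isomer's share of the two together. Saturday's flask reads 31.2% at 3.00 d and 29.7% at 6.00 d, so the ratio barely moves.

The early end is weak. Sunday's flask reads 5% and 7% at 30.0 h, a share of 41.7%, but each reading scatters by 1.5 percentage points.

Sunday's flask has more starting material than Saturday's, with equal solid reagent. I expect that to change how far it runs, not the split. My reckoning is therefore 28.4% at 15 h, 2.5 d and 15 d, with target ahead.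

The forecast differs. Starting from “The early points show isomer appearing first while target lags”, it gives 60%, 33% and 32% at those times, with target ahead.

The flask gives shares of 28.0%, 28.0% and 28.0% at those times. Target reaches 49.5% of the charge at 15 d, more than isomer of the product at 19.3%.

    starting material ⇌ other conformer (K = 0.0127, k = 0.433 /h)
    partner + other conformer → isomer of the product (k = 15.1 /M/h)
    crystals ⇌ target, rate k3*(cs3 - [target]) while solid is left; crystals form when [target] > cs3 (solubility = 3.00 mM, k = 10.9 /h)
    starting material + partner → target (k = 0.492 /M/h)
    solid reagent ⇌ partner, rate k5*(cs5 - [partner]) while solid is left; crystals form when [partner] > cs5 (solubility = 17.0 mM, k = 0.0304 /h)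

The split of 28.4% read from Saturday's flask stands beside these values because other conformer is undone into starting material. In the run without that step, the share at 15 h is 99.5% instead of 28.0%. With the step in place, other conformer follows starting material, and partner enters both outlets. This is the Curtin–Hammett case. In the neighbour charged with 0.014 M of solid reagent, the split again gives 28.4%. That flask computes to a share of 28.0%, with isomer at 7.84% of the charge and 71.1% of the starting material left.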